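**Assumption:** the target has no stereocentre and its only non-aromatic C=C is ring-locked, so it is achiral and no enantiocontrol is needed.

## Retrosynthetic overview

1. Last bond: C3–C1′, by Suzuki coupling of a fully elaborated 3-iodochromone hydroquinone with an o-hydroxy chromenyl boronate.
2. Key disconnection: C6–CH2 of the side chain. A primary alkyl radical (from anti-Markovnikov hydroboration of 2-methylbut-3-en-2-ol) adds to 3-iodochromone-5,8-quinone, and the same step delivers the 5,8-dihydroxy A ring.
3. The quinone comes from para-oxidation of 8-hydroxy-3-iodochromone; the pyranone comes from iodocyclisation of an enaminone; the acetyl group comes from directed ortho-metalation of MOM-protected catechol.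
4. B-ring fragment: resorcinol + prenal gives the 2,2-dimethylchromene; phenol-directed ortho C–H borylation puts boron at C6.
5. Ring order: A ring (catechol) → pyranone C ring → A ring oxidised to quinone and re-aromatised in the key step; B ring and its pyran made separately; fragments joined last.

## Route

**Step 1**
Reactants: 1, catechol
Product: 2, 1,2-bis(methoxymethoxy)benzene
Conditions: MOMCl (2.5 eq), i-Pr2NEt (3 eq), CH2Cl2, 0 °C → rt
Reagents that add atoms: chloromethyl methyl ether, COCCl
Why: Standard O-alkylation (MOM protection) of both phenols gives a substrate whose OMOM groups direct ortho-lithiation.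

**Step 2**
Reactants: 2, 1,2-bis(methoxymethoxy)benzene; 3, N-methoxy-N-methylacetamide
Product: 4, 1-[2,3-bis(methoxymethoxy)phenyl]ethan-1-one
Conditions: n-BuLi (1.1 eq), TMEDA, THF, 0 °C, 1 h; then 3, −78 °C → rt
Reagents that add atoms: none beyond the numbered reactants
Why: Directed ortho-metalation puts lithium at C3 (the two ortho sites are equivalent), and Weinreb acylation stops cleanly at the methyl ketone.

**Step 3**
Reactants: 4, 1-[2,3-bis(methoxymethoxy)phenyl]ethan-1-one; 5, N,N-dimethylformamide dimethyl acetal
Product: 6, (E)-1-[2,3-bis(methoxymethoxy)phenyl]-3-(dimethylamino)prop-2-en-1-one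
Conditions: 5 (3 eq), toluene, 110 °C
Reagents that add atoms: none beyond the numbered reactants
Why: Condensation of the acetyl CH3 with the amide acetal gives the (E)-enaminone; the MOM ethers prevent O-methylation or amide-acetal formation at the catechol oxygens.

**Step 4**
Reactants: 6, the enaminone
Product: 7, 8-hydroxy-3-iodo-4H-chromen-4-one
Conditions: I2 (2 eq), MeOH, rt, 1 h; then 3 M HCl, 50 °C, 2 h; aq. Na2S2O3
Reagents that add atoms: iodine, II
Why: Enaminone iodocyclisation: α-iodination gives an α-iodo-iminium that the ortho oxygen closes onto once its acid-labile MOM group is lost, Me2NH is eliminated to give the 3-iodochromone, and the HCl stage removes the remaining 8-OMOM.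

**Step 5**
Reactants: 7, 8-hydroxy-3-iodo-4H-chromen-4-one
Product: 8, 3-iodo-4H-chromene-4,5,8-trione
Conditions: PhI(OCOCF3)2 (2.2 eq), MeCN/H2O 2:1, 0 °C, 30 min; extract and use at once
Reagents that add atoms: water, O
Why: Hypervalent-iodine oxidation of a phenol with a free para position (as in 8-hydroxyquinoline → quinoline-5,8-dione): water traps the phenoxenium ion at C5 and a second oxidation gives the p-quinone, while the vinyl iodide is inert.

**Step 6 (key step)**
Reactants: 8, 3-iodo-4H-chromene-4,5,8-trione; 9, 2-methylbut-3-en-2-ol
Product: 10, 5,8-dihydroxy-6-(3-hydroxy-3-methylbutyl)-3-iodo-4H-chromen-4-one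
Conditions: 9 (3 eq), catecholborane (6.5 eq), Me2NCOMe (cat.), CH2Cl2, 40 °C; t-BuOH to destroy residual B–H; then 8 (1 eq), DMPU (1 eq), slow air (O2) feed, CH2Cl2, 0 °C → rt; aq. NaHCO3/Na2S2O4 work-up
Reagents that add atoms: none (catecholborane supplies only H; the O–B and C–B bonds are hydrolysed or lost)
Why: Proposed new method: a radical chain reductive alkylation in which O2 releases the primary radical •CH2CH2C(CH3)2O[B] from the B-alkylcatecholborane (the tertiary OH is transiently masked as its borate), the nucleophilic radical adds to quinone carbon C6, the resulting oxygen-centred radical is trapped at boron (SH2) to release the next alkyl radical, and hydrolysis plus tautomerisation gives the 6-alkyl hydroquinone. C6 is predicted because O1 donates into C5=O (vinylogous ester), leaving C8=O as the more electrophilic carbonyl with C6 as its β-carbon, the same bias that sends nucleophilic radicals to C5 of 2-alkoxy-1,4-benzoquinones. The closest known reaction type is the radical conjugate addition of B-alkylcatecholboranes or trialkylboranes to 1,4-benzoquinones, which gives 2-alkylhydroquinones. The quinone reacts far faster than chromone C2 or the C–I bond; no stereocentre is formed.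

**Step 7**
Reactants: 11, resorcinol; 12, 3-methylbut-2-enal
Product: 13, 2,2-dimethyl-2H-chromen-7-ol
Conditions: 11 (3 eq), 12 (1 eq), pyridine, 140 °C (sealed tube), 16 h; remove the minor 5-hydroxy isomer by chromatography
Reagents that add atoms: none beyond the numbered reactants
Why: Base-mediated chromenylation: aldol-type C-alkylation at the less hindered C4 of resorcinol, dehydration to the o-quinone methide and oxa-6π electrocyclisation; excess resorcinol suppresses double annulation.

**Step 8**
Reactants: 13, 2,2-dimethyl-2H-chromen-7-ol
Product: 14, 2,2-dimethyl-6-(4,4,5,5-tetramethyl-1,3,2-dioxaborolan-2-yl)-2H-chromen-7-ol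
Conditions: HBpin (1.1 eq, rt, forms ArOBpin); then [Ir(OMe)(cod)]2 (1.5 mol%), dtbpy (3 mol%), B2pin2 (1.0 eq), cyclohexane, 80 °C; MeOH work-up
Reagents that add atoms: bis(pinacolato)diboron, CC1(C)OB(OC1(C)C)B1OC(C)(C)C(C)(C)O1
Why: OBpin-directed Ir-catalysed ortho C–H borylation of a phenol: C8 is blocked by its two flanking oxygens and C5 lacks the directing effect, so boron enters at C6.

**Step 9**
Reactants: 10, the 3-iodochromone hydroquinone; 14, the chromenyl boronate (1.5 eq)
Product: 15, target
Conditions: Pd(dppf)Cl2 (5 mol%), K2CO3 (3 eq), rigorously degassed dioxane/H2O 4:1, 70 °C, Ar; work-up at pH 6 (NaH2PO4), no strong acid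
Reagents that add atoms: none
Why: Suzuki–Miyaura coupling of a 3-iodochromone with an o-hydroxyaryl boronate tolerates the free phenols and tertiary alcohol under anaerobic carbonate conditions; avoiding acid prevents chroman formation between the 5-OH and the tertiary alcohol.

## Compound list

1 | catechol | Oc1ccccc1O | starting material
2 | 1,2-bis(methoxymethoxy)benzene | COCOc1ccccc1OCOC | intermediate
3 | N-methoxy-N-methylacetamide | CC(=O)N(C)OC | starting material
4 | 1-[2,3-bis(methoxymethoxy)phenyl]ethan-1-one | CC(=O)c1cccc(OCOC)c1OCOC | intermediate
5 | N,N-dimethylformamide dimethyl acetal | COC(OC)N(C)C | starting material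
6 | (E)-1-[2,3-bis(methoxymethoxy)phenyl]-3-(dimethylamino)prop-2-en-1-one | CN(C)/C=C/C(=O)c1cccc(OCOC)c1OCOC | intermediate
7 | 8-hydroxy-3-iodo-4H-chromen-4-one | O=c1c(I)coc2c(O)cccc12 | intermediate
8 | 3-iodo-4H-chromene-4,5,8-trione | O=C1C=CC(=O)C2=C1C(=O)C(I)=CO2 | intermediate
9 | 2-methylbut-3-en-2-ol | CC(C)(O)C=C | starting material
10 | 5,8-dihydroxy-6-(3-hydroxy-3-methylbutyl)-3-iodo-4H-chromen-4-one | CC(C)(O)CCc1cc(O)c2occ(I)c(=O)c2c1O | intermediate
11 | resorcinol | Oc1cccc(O)c1 | starting material
12 | 3-methylbut-2-enal | CC(C)=CC=O | starting material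
13 | 2,2-dimethyl-2H-chromen-7-ol | CC1(C)C=Cc2ccc(O)cc2O1 | intermediate
14 | 2,2-dimethyl-6-(4,4,5,5-tetramethyl-1,3,2-dioxaborolan-2-yl)-2H-chromen-7-ol | CC1(C)C=Cc2cc(B3OC(C)(C)C(C)(C)O3)c(O)cc2O1 | intermediate
15 | 5,8-dihydroxy-6-(3-hydroxy-3-methylbutyl)-3-(7-hydroxy-2,2-dimethyl-2H-chromen-6-yl)-4H-chromen-4-one | CC(C)(O)CCc1cc(O)c2occ(-c3cc4c(cc3O)OC(C)(C)C=C4)c(=O)c2c1O | target

## Summary

Total steps: 9. Longest linear sequence: 7 (steps 1–6, then 9).

Steps most likely to fail, each with a fallback that changes the approach:

1. **Step 6.** The C6/C7 regiochemistry is a prediction (the C4 acyl group partly offsets the O1 bias), and quinone 8 is a sensitive electrophile. Fallback: move the borane radical alkylation to the start, on p-benzoquinone itself, where only one carbon site exists. Then build the chromone on the alkylated ring (silyl-protect the alcohol, Thiele–Winter acetoxylation, metalation/acylation between the two oxygens, enaminone iodocyclisation), so the heteroannulated quinone is never needed.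
2. **Step 5.** Over-oxidation, ortho-quinone formation or hydration at C2 of the product are possible. Fallback: switch to a 5,8-dimethoxy A ring made from hydroquinone (methylation, lithiation/borate oxidation to 2,5-dimethoxyphenol, ortho-acetylation, enaminone iodocyclisation). Unveil the quinone from 3-iodo-5,8-dimethoxychromone by CAN oxidative demethylation.
3. **Step 8.** Borylation at C5 or at the vinylic C–H, or alkene hydroboration, could compete. Fallback: install a halogen before the alkene exists. Resorcinol and 3-methylbut-2-enoic acid give 7-hydroxy-2,2-dimethylchroman-4-one; then C6 bromination, NaBH4 reduction/dehydration to the chromene, and Pd-catalysed Br→Bpin exchange.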